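The data come from a simulation for an exercise; noise was put on by code.

I count each unit of product in the gamma flask as one turn of the free catalyst, and I count turns to decide whether to leave this flask, the same one followed on, closed until 12 d or add catalyst to it.

- gamma: substrate 1.1 M; coupling partner 1.5 equiv; free catalyst 0.34 mol%; the very flask that is asked about, followed so far
- flask: substrate 1.1 M; coupling partner 1.50 equiv; free catalyst 0.34 mol%; time 12 d

gamma run (percent of the substrate charged)

| time / d | substrate / % | product / % |
|---|---|---|
| 0.417 | 82.8 | 16.8 |
| 0.833 | 67.5 | 32.7 |
| 1.25 | 51.9 | 47.1 |
| 1.67 | 39.4 | 61.1 |
| 2.08 | 28.2 | 71.6 |
| 2.50 | 18.0 | 81.0 |

(each reading ± 0.5 percentage points)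

- the numbers in the tables scatter by 0.5 percentage points (one standard deviation)
- the reaction counts as stopped when no species that holds the substrate changes by six tenths of a point or more over the second half of the time

* which holds at 12 d: what has brought the reaction to rest, or that it has not come to rest (forward and back rates have come level / it is still moving / no working catalyst is left / the coupling partner has run out first / all of the substrate has reacted)
* how much of the substrate has reacted by 12 d
* how much product there is at 12 d, in percent of the substrate charged

Using up the substrate takes 294 turns per catalyst. Between the first and last readings, product rises 64 percentage points in 2.08 d, which on 0.34 mol% of catalyst reads 90.6 /d. I call this the turnover rate, the turns per catalyst charged per day averaged between those two readings (a turnover frequency). At that rate the need is met in 3.25 d. But the last stretch reads 65.8 /d, slower than the average, so that time is an estimate and no bound; the slower reading, held over 12 d, offers 790 turns, more than the need, and that is an estimate too. I take one coupling partner per turn, so 1.50 equiv covers the substrate, the limiting reagent. My decision is to add nothing and leave the flask closed.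

The forecast gives all of the substrate has reacted, with conversion 99.8 % and product 99.5 %. It puts the end of the substrate at 4.5 to 6 d, against my 3.25 d, and sees “no sign of an approaching equilibrium”.

The flask gives product 100 % at conversion 100 %: all of the substrate has reacted.

substrate + free catalyst ⇌ catalyst intermediate A (K = 12.0 /M, k = 22.0 /M/h); catalyst intermediate A → catalyst intermediate B (k = 25.0 /h); coupling partner + catalyst intermediate B → catalyst intermediate C (k = 42.0 /M/h); catalyst intermediate C ⇌ catalyst intermediate D (K = 0.470, k = 20.0 /h); catalyst intermediate D → free catalyst + product (k = 65.0 /h) At 12 d it holds less substrate, 0 %, than coupling partner, 33 % of its own charge. Now take a second flask with the free catalyst thinned to 0.099 mol% and the time held. There 90.6 /d, held over 12 d, offers 108 % of the substrate charged, but the product of the run at that loading has moved by 5 points from this flask's 100 %.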